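Remark on the chemistry: the target is taken as the free bis(hydrogen sulfate) that its SMILES shows. Ring B carries the tricetin numbering in every compound, so the carbon that ends up sulfated is C3' and the two ketal oxygens sit on C4' and C5'.

Compound numbers used throughout: 1 3,4-dihydroxybenzaldehyde; 2 2,2-dimethoxypropane; 3 acetonide aldehyde; 4 2',6'-dihydroxyacetophenone; 5 chalcone; 6 flavanone (not isolated); 7 5-hydroxyflavone; 8 5-O-MOM flavone; 9 bis(pinacolato)diboron; 10 7,3'-bis-boronate (not isolated); 11 7,3'-diol; 12 protected bis(trichloroethyl sulfate); 13 deprotected bis(trichloroethyl sulfate); 14 diammonium disulfate (not isolated); 15 target.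

## Analysis of the target

Tricetin 7,3'-disulfate (15) is a flavone: a benzo-4-pyranone (rings A and C) with a phenyl ring B on C2. All carbons of the skeleton are sp2, so there is no stereocentre and no double-bond geometry to control. Five oxygens sit on the benzene rings: C5–O and C7–O on ring A, and the contiguous C3'–O, C4'–O and C5'–O on ring B. Those at C7 and C3' are hydrogen sulfate esters; the other three are free phenols. The sensitive groups are the aryl sulfate monoesters (strongly acidic, very polar, prone to acid-catalysed S–O cleavage) and the C4'/C5' catechol, which is easily oxidised and, like the C5–OH/C4=O pair, binds metal ions. The difficulty lies in differentiation and not in the skeleton: C3'–O and C5'–O are equivalent in tricetin, C4'–O lies between them, and C7–O must be told from C5–O. The strategy rests on the flavone that remains when the two sulfated oxygens are removed in thought. In that 5,4',5'-trioxygenated flavone, C7–H is the only C–H of ring A without an ortho neighbour, and C3'–H lies next to an oxygen that a five-membered ketal across C4'–O/C5'–O pulls back. These are the positions a bulky iridium boryl catalyst attacks, so both oxygens can be introduced late and together, as the only free hydroxyls of the molecule, and sulfation then needs no selectivity.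

## Retrosynthetic reasoning

**15 to 13 (through 14).** The O–CH2 bonds of two trichloroethyl sulfate esters are the last to be cleaved. The sulfates are carried as neutral diesters because the monoesters are too polar to purify through several steps and would not survive acid. The forward step has to release both sulfates under near-neutral, reductive conditions and exchange the counter-ions of salt 14 for protons.

**13 to 12.** The ketal across C4'–O/C5'–O and the methoxymethyl acetal on C5–O are restored. Both fall in one acid treatment, and this is placed before the sulfates are unmasked, while they are still acid-stable diesters.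

**12 to 11.** The two aryl O–S bonds are cut. In 11 the hydroxyls at C7 and C3' are the only nucleophiles, so one sulfurylation step serves both and no site selectivity has to be built in.

**11 to 8 and 9 (through 10).** The C7–O and C3'–O bonds are cut, which is the heart of the plan.
- These two oxygens are the ones that distinguish the sulfated from the free positions, so making them last removes the whole differentiation problem.
- In 8, C7–H and C3'–H are the two aromatic C–H bonds most open to a crowded catalyst.
- The forward reaction must convert both C–H bonds to C–B bonds of 10 with reagent 9 and then oxidise C–B to C–O, without touching the other five sp2 C–H bonds.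
- The ketal in 8 is not a spectator. It carries no aromatic C–H, and by tying C4'–O back it opens the neighbouring C3'–H.

**8 to 7.** The O–CH2 bond of the methoxymethyl ether on C5–O is cut. A free C5 phenol would be O-borylated and could steer the catalyst to C6. The ether blocks that, shields C6–H, occupies the site a carbonyl-directed borylation would choose, and later leaves together with the ketal.

**7 to 5 (through 6).** The O1–C2 bond is cut and the C2=C3 unsaturation is removed, leading back to a 2',6'-dihydroxychalcone. Either of its two equivalent hydroxyls can close ring C, and the other becomes the C5 hydroxyl, so ring A needs no protection at this stage.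

**5 to 3 and 4.** The Cα=Cβ bond of the chalcone (the future C3–C2 bond) is cut by a crossed aldol disconnection. This splits the molecule into a ring A ketone 4 and a ring B aldehyde 3, neither of which has to carry the oxygens destined for sulfation.

**3 to 1 and 2.** The two C–O bonds of the ketal are cut, giving the catechol aldehyde 1 and the acetone equivalent 2.

## Alternatives that were turned down

**Alternative 1: Friedel–Crafts closure of ring C.**
- Disconnection: the C4–C4a bond is cut, leading to the β-aryloxycinnamic acid A2, in which O1–C2 already exists from addition of a 3,5-dioxygenated phenol to an arylpropiolic ester.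
- Forward key step: activation of the carboxyl group of A2 (for example P2O5 in MeSO3H) and intramolecular acylation of the ortho carbon of the phloroglucinol ether, closing the six-membered ring C to give flavone A1.
- For it: the aromatic nucleophile is very electron-rich and its two ortho positions are equivalent, so there is no regiochemical question. All five oxygens come with the building blocks. Allyl against benzyl marks the 5,7,3' against the 4',5' oxygens cleanly.
- Against it: the acylating medium is hard on allyl and benzyl ethers of electron-rich rings (cleavage, migration to carbon). The acid must have the carboxyl cis to the aryloxy group. The ring B building block needs a gallate desymmetrised into a 3-O-allyl-4,5-di-O-benzyl pattern before the alkyne is made. After A1 there remain deallylation, a bis-sulfurylation that must spare the chelated C5 hydroxyl, and hydrogenolysis.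
- Comparison: on certainty of regiochemistry this route is stronger than a C–H functionalisation. The chosen route offers in its place roughly half the number of operations, no protecting-group work on the pyrogallol ring, and a sulfation that needs no selectivity.

**Alternative 2: ring B built from a squarate-derived cyclobutenone.**
- Disconnection: ring B is taken apart at C1'–C6' and C2'–C3', leading to the 4-chlorocyclobutenone A4 and the chromonyl vinylstannane A5.
- Forward key step: cross-coupling of A4 with A5 under zerovalent palladium catalysis (for example Pd(PPh3)4) forms C1'–C6'. The 4-vinylcyclobutenone opens thermally to a dienylketene, 6π ring closure forms C2'–C3', and tautomerisation gives phenol A3.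
- For it: the ketene carbon becomes C3' and arrives as a free hydroxyl, while C4'–O and C5'–O come from the squarate as benzyl ethers. The three ring B oxygens are therefore differentiated by construction, with no selectivity to trust.
- Against it: A5 needs a multistep chromone synthesis followed by alkyne hydrostannation, and A4 is a sensitive allylic chloride made from a squaric ester in two further steps. Tin has to be removed. In A3 only C3'–OH is free, so the C7 sulfate needs a second round: sulfurylation of C3'–OH, loss of both acetals, selective sulfurylation of C7–OH over C5–OH, then hydrogenolysis.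
- Comparison: for ring B this alternative is the stronger one, since it fixes by bond construction what the chosen route fixes by catalyst selectivity. The chosen route instead creates both sulfation sites in one operation on an easily made flavone, and sulfates them in one step.

**Alternative 3: pyranone chain folded into rings A and C.**
- Disconnection: rings A and C are both opened, leading to the 6-(2-oxo-4-arylbut-3-ynyl)-4-hydroxy-2-pyranone A7.
- Forward key step: Mg(OMe)2 opens the pyranone of A7 to a 3,5,7-trioxo ester. The methylene that becomes C4a attacks the ester carbon that becomes C8a (Claisen closure of ring A), and a phenoxide of the new phloroglucinol adds to the ynone to form O1–C2 and close ring C, giving flavone A6.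
- For it: two rings form in one biomimetic operation. Ring A needs no protecting group and emerges as the 5,7-diol, whose differentiation by the C5–OH/C4=O hydrogen bond is intrinsic.
- Against it: the polyketone can also close by aldol condensation to a resorcylate. Methoxide can add to the ynone. The phenoxide can close in the 5-exo mode to an aurone. The ring B alkynoic ester again needs a gallate with three differently treated oxygens. Removing the C3' acetal in the presence of benzyl ethers and sulfating afterwards lengthens the end of the route.
- Comparison: it is more convergent in ring construction than the chosen route, which builds the flavone by a plain chalcone sequence. The chosen route offers a precursor available in four routine steps and concentrates all uncertainty in a single step whose outcome can be read directly from the crude product.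

Key step: step 5

## Route

Step 1
Reactants: 1 3,4-dihydroxybenzaldehyde; 2 2,2-dimethoxypropane
Product: 3 2,2-dimethyl-1,3-benzodioxole-5-carbaldehyde
Conditions: TsOH·H2O (cat.), toluene, reflux, condensate returned through 4 Å molecular sieves; then short wash with dil. aq. HCl/THF, rt
Reagents that add atoms: none
Why: Acid-catalysed transketalisation; the catechol exchanges both methoxy groups of 2 and removal of methanol drives the cyclic ketal forward. A dimethyl acetal formed at the aldehyde is far more labile than the aryl ketal and is returned by the short aqueous acid wash.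

Step 2
Reactants: 3 2,2-dimethyl-1,3-benzodioxole-5-carbaldehyde; 4 1-(2,6-dihydroxyphenyl)ethanone (2',6'-dihydroxyacetophenone)
Product: 5 (E)-1-(2,6-dihydroxyphenyl)-3-(2,2-dimethyl-1,3-benzodioxol-5-yl)prop-2-en-1-one
Conditions: KOH (50% aq., excess), EtOH, 0 °C to rt; then cold 1 M HCl to pH 5
Reagents that add atoms: none
Why: Claisen–Schmidt (crossed aldol) condensation; the ketone enolate adds to the non-enolisable aldehyde and E1cB loss of hydroxide gives the conjugated enone in its thermodynamic E geometry. The ketal is inert to hydroxide.

Step 3
Reactants: 5 (E)-1-(2,6-dihydroxyphenyl)-3-(2,2-dimethyl-1,3-benzodioxol-5-yl)prop-2-en-1-one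
Product: 7 2-(2,2-dimethyl-1,3-benzodioxol-5-yl)-5-hydroxy-4H-chromen-4-one, via 5-hydroxyflavanone 6 (not isolated)
Conditions: I2 (10 mol%), DMSO, 120 °C
Reagents that add atoms: none
Why: Iodine-catalysed oxidative cyclisation of a 2'-hydroxychalcone; 6-endo oxa-Michael addition gives racemic flavanone 6, α-iodination and loss of HI give the pyranone, and DMSO reoxidises HI to I2. The two ortho hydroxyls of 5 are equivalent, so either closure gives 7, and any 6 already present in 5 converges on the same product.

Step 4
Reactants: 7 2-(2,2-dimethyl-1,3-benzodioxol-5-yl)-5-hydroxy-4H-chromen-4-one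
Product: 8 2-(2,2-dimethyl-1,3-benzodioxol-5-yl)-5-(methoxymethoxy)-4H-chromen-4-one
Conditions: NaH, DMF, 0 °C; MOMCl, 0 °C to rt
Reagents that add atoms: chloromethyl methyl ether, COCCl
Why: Williamson-type O-alkylation; NaH converts the chelated C5 phenol fully into its phenoxide, which breaks the hydrogen bond to C4=O and is alkylated by the chloromethyl ether. The ketal is stable to base.

Step 5
Reactants: 8 2-(2,2-dimethyl-1,3-benzodioxol-5-yl)-5-(methoxymethoxy)-4H-chromen-4-one; 9 bis(pinacolato)diboron
Product: 11 7-hydroxy-2-(7-hydroxy-2,2-dimethyl-1,3-benzodioxol-5-yl)-5-(methoxymethoxy)-4H-chromen-4-one (4',5'-O-isopropylidene-5-O-methoxymethyltricetin), via 7,3'-bis(pinacolboryl)flavone 10 (not isolated)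
Conditions: [Ir(OMe)(cod)]2 (3 mol%), 4,4'-di-tert-butyl-2,2'-bipyridine (6 mol%), 9 (2.5 equiv), THF, 80 °C; then NaBO3·4H2O, THF/H2O, rt
Reagents that add atoms: sodium perborate tetrahydrate NaBO3·4H2O, [Na+].[Na+].O[B-]1(O)OO[B-](O)(O)OO1 (peroxoborate dimer, water of crystallisation left out; source of both new oxygen atoms of 11, while the boron atoms of 10 come from reactant 9)
Why: The precatalyst, the bipyridine and 9 give the trivalent iridium trisboryl complex, which cleaves an arene C–H bond by oxidative addition and releases the aryl boronate by C–B reductive elimination; 9 or the pinacolborane formed regenerates the trisboryl species. The closest known reaction type is iridium-catalysed aromatic C–H borylation with one-pot oxidation of the C–B bond to a phenol, here run twice on one substrate. No ring is closed and no stereocentre is formed. The step needs site selectivity among seven sp2 C–H bonds, and the crowded catalyst should supply it: on ring A only C7–H has no ortho substituent (C6–H lies next to the MOM ether, C8–H next to O1), and on ring B C3'–H lies next to an oxygen that the five-membered ketal pulls back and that acidifies this bond, whereas C6'–H is wedged between the chromone and the ketal, C2'–H lies next to the chromone and C3–H sits between C4=O and the aryl group. The MOM ether also occupies C5, the site a carbonyl-directed borylation would choose, and once C7 and C3' carry boron every remaining C–H is flanked, so the reaction should stop at bis-boronate 10. The peroxoborate then adds to each boron, the aryl group migrates from boron to oxygen, and hydrolysis of the borate esters at mildly basic pH leaves ketal, MOM ether and pyranone untouched. The two new hydroxyls are the only free phenols of 11.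

Step 6
Reactants: 11 4',5'-O-isopropylidene-5-O-methoxymethyltricetin
Product: 12 4',5'-O-isopropylidene-5-O-methoxymethyltricetin 7,3'-bis(2,2,2-trichloroethyl sulfate)
Conditions: Cl3CCH2OSO2Cl (3 equiv), Et3N, DMAP, THF, 0 °C to rt
Reagents that add atoms: 2,2,2-trichloroethyl chlorosulfate, ClS(=O)(=O)OCC(Cl)(Cl)Cl
Why: Sulfurylation of phenols with a protected chlorosulfate (DMAP as nucleophilic catalyst, Et3N as base); the C7 and C3' hydroxyls are the only nucleophiles in 11, so both are esterified without any need for selectivity. The neutral diester can be purified on silica.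

Step 7
Reactants: 12 4',5'-O-isopropylidene-5-O-methoxymethyltricetin 7,3'-bis(2,2,2-trichloroethyl sulfate)
Product: 13 tricetin 7,3'-bis(2,2,2-trichloroethyl sulfate)
Conditions: CF3CO2H/H2O (9:1), 0 °C to rt
Reagents that add atoms: none
Why: Acid hydrolysis of the MOM acetal and of the isopropylidene ketal through oxocarbenium ions. Aryl trichloroethyl sulfate diesters cannot lose SO3 as the monoesters do and withstand CF3CO2H, which is why the acid step precedes the unmasking of the sulfates.

Step 8
Reactants: 13 tricetin 7,3'-bis(2,2,2-trichloroethyl sulfate)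
Product: 15 tricetin 7,3'-disulfate, via diammonium disulfate 14 (not isolated)
Conditions: Zn dust, HCO2NH4, MeOH, rt; filter; sulfonic acid cation-exchange resin (H+ form), H2O, 0 °C; freeze-dry at once
Reagents that add atoms: ammonium formate, [NH4+].[O-]C=O (ammonium ions of 14 only; 15 keeps no atom of it)
Why: Reductive β-elimination; Zn transfers two electrons into a C–Cl bond and the resulting carbanion expels the sulfate monoanion and 1,1-dichloroethene, while HCO2NH4 keeps the medium near neutral and supplies the counter-ions of 14. The resin then takes up ammonium and divalent zinc and releases 15 as the free acid.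

## Compound list

1 | 3,4-dihydroxybenzaldehyde | O=Cc1ccc(O)c(O)c1 | starting material
2 | 2,2-dimethoxypropane | COC(C)(C)OC | starting material
3 | 2,2-dimethyl-1,3-benzodioxole-5-carbaldehyde | O=Cc1ccc2c(c1)OC(C)(C)O2 | intermediate
4 | 1-(2,6-dihydroxyphenyl)ethanone (2',6'-dihydroxyacetophenone) | CC(=O)c1c(O)cccc1O | starting material
5 | (E)-1-(2,6-dihydroxyphenyl)-3-(2,2-dimethyl-1,3-benzodioxol-5-yl)prop-2-en-1-one | O=C(/C=C/c1ccc2c(c1)OC(C)(C)O2)c1c(O)cccc1O | intermediate
6 | racemic 2-(2,2-dimethyl-1,3-benzodioxol-5-yl)-5-hydroxychroman-4-one (not isolated) | O=C1CC(c2ccc3c(c2)OC(C)(C)O3)Oc2cccc(O)c21 | intermediate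
7 | 2-(2,2-dimethyl-1,3-benzodioxol-5-yl)-5-hydroxy-4H-chromen-4-one | O=c1cc(-c2ccc3c(c2)OC(C)(C)O3)oc2cccc(O)c12 | intermediate
8 | 2-(2,2-dimethyl-1,3-benzodioxol-5-yl)-5-(methoxymethoxy)-4H-chromen-4-one | O=c1cc(-c2ccc3c(c2)OC(C)(C)O3)oc2cccc(OCOC)c12 | intermediate
9 | bis(pinacolato)diboron | CC1(C)OB(OC1(C)C)B1OC(C)(C)C(C)(C)O1 | starting material
10 | 2-[2,2-dimethyl-7-(4,4,5,5-tetramethyl-1,3,2-dioxaborolan-2-yl)-1,3-benzodioxol-5-yl]-5-(methoxymethoxy)-7-(4,4,5,5-tetramethyl-1,3,2-dioxaborolan-2-yl)-4H-chromen-4-one (not isolated) | O=c1cc(-c2cc(B3OC(C)(C)C(C)(C)O3)c3c(c2)OC(C)(C)O3)oc2cc(B3OC(C)(C)C(C)(C)O3)cc(OCOC)c12 | intermediate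
11 | 7-hydroxy-2-(7-hydroxy-2,2-dimethyl-1,3-benzodioxol-5-yl)-5-(methoxymethoxy)-4H-chromen-4-one (4',5'-O-isopropylidene-5-O-methoxymethyltricetin) | O=c1cc(-c2cc(O)c3c(c2)OC(C)(C)O3)oc2cc(O)cc(OCOC)c12 | intermediate
12 | 4',5'-O-isopropylidene-5-O-methoxymethyltricetin 7,3'-bis(2,2,2-trichloroethyl sulfate) | O=c1cc(-c2cc(OS(=O)(=O)OCC(Cl)(Cl)Cl)c3c(c2)OC(C)(C)O3)oc2cc(OS(=O)(=O)OCC(Cl)(Cl)Cl)cc(OCOC)c12 | intermediate
13 | tricetin 7,3'-bis(2,2,2-trichloroethyl sulfate) | O=c1cc(-c2cc(O)c(O)c(OS(=O)(=O)OCC(Cl)(Cl)Cl)c2)oc2cc(OS(=O)(=O)OCC(Cl)(Cl)Cl)cc(O)c12 | intermediate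
14 | tricetin 7,3'-disulfate diammonium salt (not isolated) | [NH4+].[NH4+].O=c1cc(-c2cc(O)c(O)c(OS(=O)(=O)[O-])c2)oc2cc(OS(=O)(=O)[O-])cc(O)c12 | intermediate
15 | tricetin 7,3'-disulfate | O=c1cc(-c2cc(O)c(O)c(OS(=O)(=O)O)c2)oc2cc(OS(=O)(=O)O)cc(O)c12 | target

## Step count and least certain steps

Total step count: 8. Longest linear sequence: 8 steps (1, 3, 5, 7, 8, 11, 12, 13, 15); compound 4 enters in step 2 and compound 9 in step 5.

**Step 5 (key step).**
- What may go wrong: the ring B site has one ortho neighbour and the methyl groups of the ketal stand near it, so borylation of ring B may be slow or drift towards C2'–H, leaving a mono-boronate at C7 or a mixture. The pinacolborane formed may also reduce the pyranone in conjugate fashion.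
- Fallback: C–H oxidation is given up and all five oxygens come with the building blocks. It sets out from 2 and rejoins at 13.
  - 2 ketalises commercial methyl gallate (TsOH, toluene, reflux) to methyl 7-hydroxy-2,2-dimethyl-1,3-benzodioxole-5-carboxylate F1.
  - Benzylation (BnBr, K2CO3, DMF) gives methyl 7-(benzyloxy)-2,2-dimethyl-1,3-benzodioxole-5-carboxylate F2.
  - LiAlH4 reduction gives [7-(benzyloxy)-2,2-dimethyl-1,3-benzodioxol-5-yl]methanol F3, and MnO2 oxidation gives 7-(benzyloxy)-2,2-dimethyl-1,3-benzodioxole-5-carbaldehyde F4.
  - Claisen–Schmidt condensation of F4 with commercial 1-[2,4-bis(benzyloxy)-6-hydroxyphenyl]ethanone (KOH, EtOH) gives (E)-3-[7-(benzyloxy)-2,2-dimethyl-1,3-benzodioxol-5-yl]-1-[2,4-bis(benzyloxy)-6-hydroxyphenyl]prop-2-en-1-one F5.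
  - I2 in DMSO closes it to 5,7,3'-tri-O-benzyl-4',5'-O-isopropylidenetricetin F6, and hydrogenolysis (H2, Pd/C, EtOAc/THF) frees 4',5'-O-isopropylidenetricetin F7.
  - Because the C5 hydroxyl is locked in its hydrogen bond to C4=O, two equivalents of the chlorosulfate under the conditions of step 6 should give 4',5'-O-isopropylidenetricetin 7,3'-bis(2,2,2-trichloroethyl sulfate) F8.
  - The aqueous acid of step 7 takes F8 to 13.

**Step 1.**
- What may go wrong: the electron-poor catechol ketalises slowly while the aldehyde is tied up as its dimethyl acetal, so conversion may stall and condensation by-products may build up.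
- Fallback: the carbonyl is carried at the ester level during ketalisation. It sets out from 2, which is condensed with commercial methyl 3,4-dihydroxybenzoate (TsOH, toluene, reflux) to methyl 2,2-dimethyl-1,3-benzodioxole-5-carboxylate F9. LiAlH4 gives (2,2-dimethyl-1,3-benzodioxol-5-yl)methanol F10, and MnO2 returns to the route at 3.

**Step 2.**
- What may go wrong: enolisation of the doubly deprotonated ketone is slow, so the aldehyde may be consumed by disproportionation, and the chalcone may close partly to the flavanone on acidification.
- Fallback: one hydroxyl is masked first. It sets out from 4, rejoins at 8, and makes steps 3 and 4 unnecessary.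
  - 4 with MOMCl and iPr2NEt in CH2Cl2 gives 1-[2-hydroxy-6-(methoxymethoxy)phenyl]ethanone F11.
  - Condensation with 3 (KOH, EtOH) gives (E)-3-(2,2-dimethyl-1,3-benzodioxol-5-yl)-1-[2-hydroxy-6-(methoxymethoxy)phenyl]prop-2-en-1-one F12.
  - NaOAc in refluxing EtOH closes it to racemic 2-(2,2-dimethyl-1,3-benzodioxol-5-yl)-5-(methoxymethoxy)chroman-4-one F13.
  - I2 in pyridine at 90 °C dehydrogenates F13 to 8.

**Step 3.**
- What may go wrong: HI and the water formed at 120 °C may cleave the ketal before the oxidation is complete.
- Fallback: ring closure and oxidation are separated and kept free of strong acid. It sets out from 5, which NaOAc in refluxing EtOH closes to flavanone 6, now isolated. DDQ in refluxing dioxane dehydrogenates 6 and returns to the route at 7. No new compound is made.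

**Step 8.**
- What may go wrong: divalent zinc may be bound by the C5–OH/C4=O and catechol sites and drag the product into insoluble complexes, and the aryl sulfates may hydrolyse during the exchange to the free acid.
- Fallback: a sulfate protecting group that is removed by nucleophilic dealkylation replaces the reductive one. It sets out from 11 and rejoins at 15.
  - 11 with neopentyl chlorosulfate, Et3N and DMAP gives 4',5'-O-isopropylidene-5-O-methoxymethyltricetin 7,3'-bis(neopentyl sulfate) F14.
  - CF3CO2H/H2O gives tricetin 7,3'-bis(neopentyl sulfate) F15.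
  - NaN3 in DMF at 70 °C removes both neopentyl groups by SN2 attack at carbon and gives tricetin 7,3'-disulfate disodium salt F16.
  - Cold passage through the sulfonic acid resin gives 15.

## Further compounds

F1 | step 5 | methyl 7-hydroxy-2,2-dimethyl-1,3-benzodioxole-5-carboxylate | COC(=O)c1cc(O)c2c(c1)OC(C)(C)O2
F2 | step 5 | methyl 7-(benzyloxy)-2,2-dimethyl-1,3-benzodioxole-5-carboxylate | COC(=O)c1cc(OCc2ccccc2)c2c(c1)OC(C)(C)O2
F3 | step 5 | [7-(benzyloxy)-2,2-dimethyl-1,3-benzodioxol-5-yl]methanol | OCc1cc(OCc2ccccc2)c2c(c1)OC(C)(C)O2
F4 | step 5 | 7-(benzyloxy)-2,2-dimethyl-1,3-benzodioxole-5-carbaldehyde | O=Cc1cc(OCc2ccccc2)c2c(c1)OC(C)(C)O2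
F5 | step 5 | (E)-3-[7-(benzyloxy)-2,2-dimethyl-1,3-benzodioxol-5-yl]-1-[2,4-bis(benzyloxy)-6-hydroxyphenyl]prop-2-en-1-one | O=C(/C=C/c1cc(OCc2ccccc2)c2c(c1)OC(C)(C)O2)c1c(O)cc(OCc2ccccc2)cc1OCc1ccccc1
F6 | step 5 | 5,7,3'-tri-O-benzyl-4',5'-O-isopropylidenetricetin | O=c1cc(-c2cc(OCc3ccccc3)c3c(c2)OC(C)(C)O3)oc2cc(OCc3ccccc3)cc(OCc3ccccc3)c12
F7 | step 5 | 4',5'-O-isopropylidenetricetin | O=c1cc(-c2cc(O)c3c(c2)OC(C)(C)O3)oc2cc(O)cc(O)c12
F8 | step 5 | 4',5'-O-isopropylidenetricetin 7,3'-bis(2,2,2-trichloroethyl sulfate) | O=c1cc(-c2cc(OS(=O)(=O)OCC(Cl)(Cl)Cl)c3c(c2)OC(C)(C)O3)oc2cc(OS(=O)(=O)OCC(Cl)(Cl)Cl)cc(O)c12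
F9 | step 1 | methyl 2,2-dimethyl-1,3-benzodioxole-5-carboxylate | COC(=O)c1ccc2c(c1)OC(C)(C)O2
F10 | step 1 | (2,2-dimethyl-1,3-benzodioxol-5-yl)methanol | OCc1ccc2c(c1)OC(C)(C)O2
F11 | step 2 | 1-[2-hydroxy-6-(methoxymethoxy)phenyl]ethanone | CC(=O)c1c(O)cccc1OCOC
F12 | step 2 | (E)-3-(2,2-dimethyl-1,3-benzodioxol-5-yl)-1-[2-hydroxy-6-(methoxymethoxy)phenyl]prop-2-en-1-one | O=C(/C=C/c1ccc2c(c1)OC(C)(C)O2)c1c(O)cccc1OCOC
F13 | step 2 | racemic 2-(2,2-dimethyl-1,3-benzodioxol-5-yl)-5-(methoxymethoxy)chroman-4-one | O=C1CC(c2ccc3c(c2)OC(C)(C)O3)Oc2cccc(OCOC)c21
F0 | step 3 | none | none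
F14 | step 8 | 4',5'-O-isopropylidene-5-O-methoxymethyltricetin 7,3'-bis(neopentyl sulfate) | O=c1cc(-c2cc(OS(=O)(=O)OCC(C)(C)C)c3c(c2)OC(C)(C)O3)oc2cc(OS(=O)(=O)OCC(C)(C)C)cc(OCOC)c12
F15 | step 8 | tricetin 7,3'-bis(neopentyl sulfate) | O=c1cc(-c2cc(O)c(O)c(OS(=O)(=O)OCC(C)(C)C)c2)oc2cc(OS(=O)(=O)OCC(C)(C)C)cc(O)c12
F16 | step 8 | tricetin 7,3'-disulfate disodium salt | [Na+].[Na+].O=c1cc(-c2cc(O)c(O)c(OS(=O)(=O)[O-])c2)oc2cc(OS(=O)(=O)[O-])cc(O)c12
A1 | alternative 1 | 5,7,3'-tri-O-allyl-4',5'-di-O-benzyltricetin | O=c1cc(-c2cc(OCC=C)c(OCc3ccccc3)c(OCc3ccccc3)c2)oc2cc(OCC=C)cc(OCC=C)c12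
A2 | alternative 1 | (Z)-3-[3-(allyloxy)-4,5-bis(benzyloxy)phenyl]-3-[3,5-bis(allyloxy)phenoxy]prop-2-enoic acid | OC(=O)/C=C(\Oc1cc(OCC=C)cc(OCC=C)c1)c1cc(OCC=C)c(OCc2ccccc2)c(OCc2ccccc2)c1
A3 | alternative 2 | 4',5'-di-O-benzyl-5,7-di-O-methoxymethyltricetin | O=c1cc(-c2cc(O)c(OCc3ccccc3)c(OCc3ccccc3)c2)oc2cc(OCOC)cc(OCOC)c12
A4 | alternative 2 | 2,3-bis(benzyloxy)-4-chlorocyclobut-2-en-1-one | O=C1C(OCc2ccccc2)=C(OCc2ccccc2)C1Cl
A5 | alternative 2 | 5,7-bis(methoxymethoxy)-2-[1-(tributylstannyl)ethenyl]-4H-chromen-4-one | C=C(c1cc(=O)c2c(OCOC)cc(OCOC)cc2o1)[Sn](CCCC)(CCCC)CCCC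
A6 | alternative 3 | 4',5'-di-O-benzyl-3'-O-methoxymethyltricetin | O=c1cc(-c2cc(OCOC)c(OCc3ccccc3)c(OCc3ccccc3)c2)oc2cc(O)cc(O)c12
A7 | alternative 3 | 6-{4-[3,4-bis(benzyloxy)-5-(methoxymethoxy)phenyl]-2-oxobut-3-yn-1-yl}-4-hydroxy-2H-pyran-2-one | O=C(Cc1cc(O)cc(=O)o1)C#Cc1cc(OCOC)c(OCc2ccccc2)c(OCc2ccccc2)c1
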